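**Plan**

- Retrosynthetic cuts: the butenolide at C13–C16 and O15–C16 (carbon monoxide) and at C12=C13 (aldehyde plus propargyl alcohol); C17–O and C8–H (exocyclic alkene); ring A and ring B at C4–C5 and C9–C10; the chain at C1–C2 and C11–C12.
- Forward order: geranyl chloride is extended by C12, oxidized at its terminal trans-methyl (C1) and joined to a 2-methylacetoacetate; one oxidative radical bicyclization builds ring A, then ring B; C17 is added by hydroboration; the lactone ring is made last.
- Stereochemistry: absolute sense from an 8-phenylmenthyl ester; C4, C5, C9 and C10 from the chair–chair cyclization of the E,E-diene; C3 by axial hydride delivery; C8 by equilibration of the C17 aldehyde to its equatorial epimer.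
- Enabling feature: the lactone ring C13–C14–C15–O15–C16 is a 2,3-allenol plus CO. In C12=C13=C14–C15–OH, O15 holds a ruthenium-bound CO carbon (C16) over the sp carbon C13; bonding there leaves C13=C14 in the ring and C12 to take up hydrogen.
- Labdane numbering is used; faces refer to the usual drawing with ring A at the left: C20 and C19 α (axial), H5 and H9 β, 3-O and the C9 chain α (equatorial), 17-CH2OH β (equatorial) in the target.

Key step: step 17

Assumption: the route is written for the 8-phenylmenthol antipode whose ester shields one face of the ytterbium-chelated keto ester radical so as to give the 10α-methyl (ent) series.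

**Route**

Step 1
Reactants: 1 geranyl chloride
Product: 3 homogeraniol, via homogeranyl(isopropoxy)dimethylsilane 2 (not isolated)
Conditions: i-PrO(Me)2SiCH2MgCl (from the chloromethylsilane and Mg, THF), Li2CuCl4 (3 mol%), THF, −10 to 20 °C; then KF, KHCO3, 30% H2O2, MeOH/THF, 20 °C
Reagents that add atoms: (chloromethyl)isopropoxydimethylsilane, CC(C)O[Si](C)(C)CCl (gives C12); hydrogen peroxide, OO (gives the hydroxyl oxygen)
Why: Copper-catalysed Grignard allylic substitution takes place at the primary carbon with retention of the E alkene, and the Tamao oxidation then replaces C–Si by C–OH, so the silylmethyl Grignard serves as a hydroxymethyl anion.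

Step 2
Reactants: 3 homogeraniol
Product: 4 homogeranyl benzyl ether
Conditions: NaH, BnBr, Bu4NI (cat.), THF, 0 to 20 °C
Reagents that add atoms: benzyl bromide, BrCc1ccccc1
Why: Williamson etherification of the primary alkoxide; the benzyl ether is inert to every step up to its hydrogenolysis.

Step 3
Reactants: 4 homogeranyl benzyl ether
Product: 5 terminal (E)-allylic alcohol
Conditions: SeO2 (0.3 equiv), t-BuOOH (3 equiv), salicylic acid (0.1 equiv), CH2Cl2, 20 °C, stopped at partial conversion with recovery of 4
Reagents that add atoms: tert-butyl hydroperoxide, CC(C)(C)OO; selenium dioxide, O=[Se]=O (carries the oxygen to C1)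
Why: Riley allylic oxidation (ene reaction and [2,3]-shift at selenium, turned over by the hydroperoxide) is E-selective for the trans-methyl of the terminal, more accessible trisubstituted alkene.

Step 4
Reactants: 5 terminal (E)-allylic alcohol
Product: 6 allylic bromide
Conditions: PBr3 (0.4 equiv), Et2O, −10 °C
Reagents that add atoms: phosphorus tribromide, BrP(Br)Br
Why: SN2 displacement of the phosphite ester at low temperature gives the primary allylic bromide without allylic transposition or loss of alkene geometry.

Step 5
Reactants: 7 8-phenylmenthol (antipode chosen for the 10α-methyl product of step 7); 8 ethyl 2-methyl-3-oxobutanoate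
Product: 9 8-phenylmenthyl 2-methyl-3-oxobutanoate
Conditions: DMAP (0.2 equiv), toluene, reflux with removal of EtOH
Reagents that add atoms: none
Why: DMAP-catalysed transesterification of a β-keto ester (through the acylketene) is driven by distilling off ethanol and works with hindered secondary alcohols.

Step 6
Reactants: 9 8-phenylmenthyl 2-methyl-3-oxobutanoate; 6 allylic bromide
Product: 11 polyene keto ester, via sodium lithium dienolate 10 (not isolated)
Conditions: NaH (1.1 equiv), THF, 0 °C; n-BuLi (1.05 equiv), 0 °C; then 6, 0 to 20 °C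
Reagents that add atoms: none
Why: γ-Alkylation of a β-keto ester dianion: the terminal carbanion is the more nucleophilic site and displaces the allylic bromide by SN2; C2 of the product is an epimer mixture, which does not matter because it becomes a radical centre.

Step 7
Reactants: 11 polyene keto ester
Product: 12 bicyclic keto ester
Conditions: Mn(OAc)3·2H2O (2.2 equiv), Cu(OAc)2·H2O (1 equiv), Yb(OTf)3 (1 equiv), CF3CH2OH, 0 °C
Reagents that add atoms: none
Why: Oxidative free-radical polyene cyclization: Mn(OAc)3 turns the Yb-chelated keto ester into its α-radical, which adds 6-endo to C5 and then 6-endo to C9 through a chair–chair array of the E,E-diene (trans ring fusion, C9 chain equatorial, ester axial and cis to C20), the phenyl group of the auxiliary blocking one face of the chelate and so fixing the absolute sense, and Cu(OAc)2 oxidizes the tertiary C8 radical to the less substituted exocyclic alkene.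

Step 8
Reactants: 12 bicyclic keto ester
Product: 13 3,19-diol
Conditions: LiAlH4 (4 equiv), THF, 0 °C to reflux; aqueous NaOH work-up
Reagents that add atoms: none
Why: LiAlH4 delivers hydride to the C3 ketone along the axial (β) trajectory, away from the axial C4 substituent, to give the equatorial 3α-alcohol, and reduces the hindered ester to the 19-CH2OH with release of the auxiliary.

Step 9
Reactants: 13 3,19-diol
Product: 14 3,19-acetonide
Conditions: 2,2-dimethoxypropane, PPTS (cat.), CH2Cl2, 20 °C
Reagents that add atoms: 2,2-dimethoxypropane, COC(C)(C)OC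
Why: Acetal exchange closes the six-membered 1,3-dioxane on the cis-disposed 3-OH and 19-OH.

Step 10
Reactants: 14 3,19-acetonide
Product: 16 17-alcohol (C8 epimers), via C17 alkylborane 15 (not isolated)
Conditions: BH3·THF, THF, 0 to 20 °C; then NaOH, 30% H2O2, 0 to 20 °C
Reagents that add atoms: hydrogen peroxide, OO
Why: Brown hydroboration–oxidation puts boron on the terminal carbon C17; borane should approach mainly from the β face, opposite the axial C20 methyl, so the axial 17-CH2OH epimer is expected to prevail, and both C8 epimers are carried on because step 12 makes them converge.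

Step 11
Reactants: 16 17-alcohol (C8 epimers)
Product: 17 17-aldehyde (C8 epimers)
Conditions: Dess–Martin periodinane, NaHCO3, CH2Cl2, 20 °C
Reagents that add atoms: none
Why: Dess–Martin oxidation of a primary alcohol under buffered conditions that leave the acetonide and the benzyl ether untouched.

Step 12
Reactants: 17 17-aldehyde (C8 epimers)
Product: 19 equatorial 17-alcohol, via equatorial 17-aldehyde 18 (not isolated)
Conditions: NaOMe (0.3 equiv), MeOH, 20 °C until equilibrated; then NaBH4, 0 °C
Reagents that add atoms: none
Why: Base-mediated epimerization through the enolate places the C8 formyl group equatorial (β, trans to the C9 chain and free of the 1,3-diaxial contact with C20), and NaBH4 reduction in the same flask fixes this thermodynamic configuration as the 17-alcohol.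

Step 13
Reactants: 19 equatorial 17-alcohol
Product: 20 17-silyl ether
Conditions: TBSCl, imidazole, DMF, 20 °C
Reagents that add atoms: tert-butyldimethylsilyl chloride, CC(C)(C)[Si](C)(C)Cl
Why: Standard silylation of the primary alcohol; the silyl ether keeps O17 from forming a lactol with the C12 aldehyde made in step 15 and falls in the final acid step.

Step 14
Reactants: 20 17-silyl ether
Product: 21 12-alcohol
Conditions: H2 (1 atm), 10% Pd/C, EtOAc, 20 °C
Reagents that add atoms: none
Why: Hydrogenolysis of the benzyl ether over palladium on carbon in a neutral solvent spares the silyl ether and the acetonide.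

Step 15
Reactants: 21 12-alcohol
Product: 22 12-aldehyde
Conditions: Dess–Martin periodinane, NaHCO3, CH2Cl2, 0 to 20 °C
Reagents that add atoms: none
Why: Dess–Martin oxidation gives the aldehyde without touching the other, protected oxygens; it is used at once.

Step 16
Reactants: 22 12-aldehyde; 23 propargyl alcohol
Product: 25 2,3-allenol, via propargylic amine 24 (not isolated)
Conditions: 23 (1.5 equiv), CuBr2 (20 mol%), (S)-α,α-diphenylprolinol (1.1 equiv), 1,4-dioxane, 130 °C, sealed tube
Reagents that add atoms: none
Why: Allenation of a terminal alkyne with an aldehyde (Crabbé-type homologation): copper-mediated three-component coupling gives the propargylic amine, whose 1,5-hydride shift and β-elimination give the 1,3-disubstituted allene; the allene axis is erased in step 17, so its configuration is immaterial.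

Step 17
Reactants: 25 2,3-allenol
Product: 26 protected butenolide
Conditions: Ru3(CO)12 (2 mol%), CO (10 atm), Et3N, 100 °C
Reagents that add atoms: carbon monoxide, [C-]#[O+]
Why: Et3N and Ru3(CO)12 under CO should turn the C15 hydroxyl into a ruthenium alkoxycarbonyl (Ru–C16(=O)–O15), and migratory insertion of the distal allene π bond C12=C13 into the Ru–C16 bond then forms the C13–C16 bond and closes the lactone, leaving a π-allyl ruthenium hydride over C12–C13–C14 that reductively eliminates with hydrogen at C12. The closest known reaction type is the Ru3(CO)12-catalysed cyclocarbonylation of 2,3-allenyl alcohols to 3-substituted furan-2(5H)-ones. The five-membered ring closes in an exo mode with respect to C12=C13, with C13=C14 staying inside the ring as the butenolide alkene, and the attacking carbon lies in the plane of the C14 substituents, which is where that π bond points. No stereocentre is formed, and the allene axis is erased. The step needs attack at the central allene carbon and hydrogen delivery to C12 and not C14: the short O15–C15–C14 tether lets C16 reach only C13, and the conjugated endocyclic lactone is both the product of reductive elimination at the less hindered allyl terminus and the thermodynamic isomer under the basic, hydride-containing conditions. The silyl ether and the acetonide are inert to Et3N and CO, and no other hydroxyl is free to be carbonylated.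

Step 18
Reactants: 26 protected butenolide
Product: 27 14-deoxy-17-hydroxyandrographolide
Conditions: 1 M aq. HCl, THF, 20 °C
Reagents that add atoms: none
Why: Aqueous acid hydrolyses the acetonide and the primary silyl ether together, and the conjugated butenolide is stable to these conditions.

**Compound list**

1 | geranyl chloride, (2E)-1-chloro-3,7-dimethylocta-2,6-diene | CC(C)=CCC/C(C)=C/CCl | starting material
2 | [(3E)-4,8-dimethylnona-3,7-dien-1-yl](isopropoxy)dimethylsilane | CC(C)=CCC/C(C)=C/CC[Si](C)(C)OC(C)C | intermediate (not isolated)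
3 | homogeraniol, (3E)-4,8-dimethylnona-3,7-dien-1-ol | CC(C)=CCC/C(C)=C/CCO | intermediate
4 | homogeranyl benzyl ether | CC(C)=CCC/C(C)=C/CCOCc1ccccc1 | intermediate
5 | (2E,6E)-9-(benzyloxy)-2,6-dimethylnona-2,6-dien-1-ol | OC/C(C)=C/CC/C(C)=C/CCOCc1ccccc1 | intermediate
6 | (2E,6E)-9-(benzyloxy)-1-bromo-2,6-dimethylnona-2,6-diene | BrC/C(C)=C/CC/C(C)=C/CCOCc1ccccc1 | intermediate
7 | 8-phenylmenthol, 5-methyl-2-(2-phenylpropan-2-yl)cyclohexan-1-ol (one enantiomer; configuration of the auxiliary not encoded in the SMILES of 7, 9–12 and F1–F4) | CC1CCC(C(C1)O)C(C)(C)c1ccccc1 | starting material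
8 | ethyl 2-methyl-3-oxobutanoate | CCOC(=O)C(C)C(C)=O | starting material
9 | 8-phenylmenthyl 2-methyl-3-oxobutanoate (C2 epimers) | CC(=O)C(C)C(=O)OC1CC(C)CCC1C(C)(C)c1ccccc1 | intermediate
10 | sodium lithium dienolate (dianion) of 9 | [Na+].[Li+].C=C([O-])C(C)=C([O-])OC1CC(C)CCC1C(C)(C)c1ccccc1 | intermediate (not isolated)
11 | 8-phenylmenthyl (6E,10E)-13-(benzyloxy)-2,6,10-trimethyl-3-oxotrideca-6,10-dienoate (C2 epimers) | CC(C(=O)CC/C(C)=C/CC/C(C)=C/CCOCc1ccccc1)C(=O)OC1CC(C)CCC1C(C)(C)c1ccccc1 | intermediate
12 | 8-phenylmenthyl 12-(benzyloxy)-3-oxo-13,14,15,16-tetranorlabd-8(17)-en-19-oate, ent series (ester axial and cis to C20, H5 β, C9 chain α) | C[C@]1(C(=O)OC3CC(C)CCC3C(C)(C)c4ccccc4)[C@H]2CCC(=C)[C@@H](CCOCc5ccccc5)[C@]2(C)CCC1=O | intermediate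
13 | 12-(benzyloxy)-13,14,15,16-tetranorlabd-8(17)-ene-3,19-diol, ent series (3-OH α, equatorial) | C[C@]1(CO)[C@H]2CCC(=C)[C@@H](CCOCc3ccccc3)[C@]2(C)CC[C@H]1O | intermediate
14 | 3,19-acetonide of 13 | C[C@]1(COC4(C)C)[C@H]2CCC(=C)[C@@H](CCOCc3ccccc3)[C@]2(C)CC[C@H]1O4 | intermediate
15 | C17 alkylborane from 14 (C8 epimers, C8 not specified) | C[C@]1(COC4(C)C)[C@H]2CCC(CB)[C@@H](CCOCc3ccccc3)[C@]2(C)CC[C@H]1O4 | intermediate (not isolated)
16 | 12-(benzyloxy)-3,19-(isopropylidenedioxy)-13,14,15,16-tetranorlabdan-17-ol, ent series (C8 epimers, C8 not specified) | C[C@]1(COC4(C)C)[C@H]2CCC(CO)[C@@H](CCOCc3ccccc3)[C@]2(C)CC[C@H]1O4 | intermediate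
17 | the corresponding 17-aldehyde (C8 epimers, C8 not specified) | C[C@]1(COC4(C)C)[C@H]2CCC(C=O)[C@@H](CCOCc3ccccc3)[C@]2(C)CC[C@H]1O4 | intermediate
18 | 17-aldehyde with equatorial (β) formyl group, H8 α | C[C@]1(COC4(C)C)[C@H]2CC[C@H](C=O)[C@@H](CCOCc3ccccc3)[C@]2(C)CC[C@H]1O4 | intermediate (not isolated)
19 | 17-alcohol with equatorial (β) CH2OH, H8 α | C[C@]1(COC4(C)C)[C@H]2CC[C@H](CO)[C@@H](CCOCc3ccccc3)[C@]2(C)CC[C@H]1O4 | intermediate
20 | 17-O-tert-butyldimethylsilyl ether of 19 | C[C@]1(COC4(C)C)[C@H]2CC[C@H](CO[Si](C)(C)C(C)(C)C)[C@@H](CCOCc3ccccc3)[C@]2(C)CC[C@H]1O4 | intermediate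
21 | 12-alcohol (benzyl removed) | C[C@]1(COC4(C)C)[C@H]2CC[C@H](CO[Si](C)(C)C(C)(C)C)[C@@H](CCO)[C@]2(C)CC[C@H]1O4 | intermediate
22 | 12-aldehyde | C[C@]1(COC4(C)C)[C@H]2CC[C@H](CO[Si](C)(C)C(C)(C)C)[C@@H](CC=O)[C@]2(C)CC[C@H]1O4 | intermediate
23 | propargyl alcohol, prop-2-yn-1-ol | C#CCO | starting material
24 | propargylic amine: C12 bears the (S)-2-(hydroxydiphenylmethyl)pyrrolidin-1-yl group and the C13≡C14–C15H2OH chain (C12 not specified) | C[C@]1(COC4(C)C)[C@H]2CC[C@H](CO[Si](C)(C)C(C)(C)C)[C@@H](CC(C#CCO)N5CCC[C@H]5C(O)(c6ccccc6)c6ccccc6)[C@]2(C)CC[C@H]1O4 | intermediate (not isolated)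
25 | 2,3-allenol, side chain C11H2–C12H=C13=C14H–C15H2OH (allene axis not specified) | C[C@]1(COC4(C)C)[C@H]2CC[C@H](CO[Si](C)(C)C(C)(C)C)[C@@H](CC=C=CCO)[C@]2(C)CC[C@H]1O4 | intermediate
26 | 14-deoxy-17-hydroxyandrographolide 3,19-acetonide 17-O-tert-butyldimethylsilyl ether | C[C@]1(COC4(C)C)[C@H]2CC[C@H](CO[Si](C)(C)C(C)(C)C)[C@@H](CCC3=CCOC3=O)[C@]2(C)CC[C@H]1O4 | intermediate
27 | 14-deoxy-17-hydroxyandrographolide | C[C@]1(CO)[C@H]2CC[C@H](CO)[C@@H](CCC3=CCOC3=O)[C@]2(C)CC[C@H]1O | target

**Count and risks**

Total step count: 18. Longest linear sequence: 17 steps from geranyl chloride 1 (steps 1–4 and 6–18); step 5 is the side branch.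

The three steps most likely to fail:

1. Step 7. What may go wrong: weak face discrimination by the auxiliary when the radical carbon is fully substituted, loss of control at C4, or termination to ring alkenes instead of the exocyclic one. The fallback sets out from 6 and 7 and comes back at 12, with the C4 methyl added after the rings are made. Alcohol 7 and ethyl acetoacetate give 8-phenylmenthyl 3-oxobutanoate F1 (DMAP, toluene, reflux). NaH then n-BuLi give its sodium lithium dienolate F2, which is alkylated with 6 to the unmethylated polyene keto ester F3. The same Mn(OAc)3/Cu(OAc)2/Yb(OTf)3 cyclization, now of a secondary chelated radical, gives the bicyclic β-keto ester F4. C-Methylation (K2CO3, MeI, acetone) should take place from the equatorial side, away from the axial C20 methyl, leaving the ester axial, and so gives 12.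

2. Step 16. What may go wrong: self-condensation of the enolizable aldehyde through its enamine at 130 °C, or stalling at the propargylic amine. The fallback sets out from 22 and comes back at 25, making the allene by reductive transposition. The lithium acetylide of 4-methoxybenzyl propargyl ether (n-BuLi, THF, −78 °C) adds to 22 to give the propargylic alcohol F5 (C12 epimers). Mitsunobu displacement with 2-nitrobenzenesulfonylhydrazide (PPh3, diethyl azodicarboxylate, THF, −15 to 20 °C), followed by loss of sulfinate and retro-ene loss of N2 from the diazene, gives the allenyl 4-methoxybenzyl ether F6. DDQ (CH2Cl2, pH 7 buffer) frees the allenol 25.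

3. Step 17. What may go wrong: isomerization of the allene by ruthenium hydride before insertion, or incomplete carbonylation. The fallback sets out from 22 and comes back at 27; the lactone is brought in whole and the double bond is then moved into the ring. Wittig reaction of 22 with α-(triphenylphosphoranylidene)-γ-butyrolactone (toluene, 80 °C) gives the protected (E)-alkylidene lactone F7. 1 M aq. HCl in THF removes the acetonide and the silyl ether to give the (E)-alkylidene lactone triol F8. RhCl3·3H2O (cat.) in ethanol at reflux should move the exocyclic double bond into the ring to give the more stable butenolide 27.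

**Further compounds**

F1 | step 7 | 8-phenylmenthyl 3-oxobutanoate | CC(=O)CC(=O)OC1CC(C)CCC1C(C)(C)c1ccccc1
F2 | step 7 | sodium lithium dienolate (dianion) of F1 | [Na+].[Li+].C=C([O-])C=C([O-])OC1CC(C)CCC1C(C)(C)c1ccccc1
F3 | step 7 | 8-phenylmenthyl (6E,10E)-13-(benzyloxy)-6,10-dimethyl-3-oxotrideca-6,10-dienoate | O=C(CC(=O)OC1CC(C)CCC1C(C)(C)c1ccccc1)CC/C(C)=C/CC/C(C)=C/CCOCc1ccccc1
F4 | step 7 | bicyclic β-keto ester lacking the C4 methyl (C4 enolizable, not specified) | O=C(OC3CC(C)CCC3C(C)(C)c4ccccc4)C1[C@H]2CCC(=C)[C@@H](CCOCc5ccccc5)[C@]2(C)CCC1=O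
F5 | step 16 | propargylic alcohol, side chain C11H2–C12H(OH)–C13≡C14–C15H2–O-(4-methoxybenzyl) | C[C@]1(COC4(C)C)[C@H]2CC[C@H](CO[Si](C)(C)C(C)(C)C)[C@@H](CC(O)C#CCOCc5ccc(OC)cc5)[C@]2(C)CC[C@H]1O4
F6 | step 16 | allenyl 4-methoxybenzyl ether (4-methoxybenzyl ether of 25) | C[C@]1(COC4(C)C)[C@H]2CC[C@H](CO[Si](C)(C)C(C)(C)C)[C@@H](CC=C=CCOCc5ccc(OC)cc5)[C@]2(C)CC[C@H]1O4
F7 | step 17 | protected (E)-alkylidene lactone, C12=C13 exocyclic | C[C@]1(COC4(C)C)[C@H]2CC[C@H](CO[Si](C)(C)C(C)(C)C)[C@@H](C/C=C3\CCOC3=O)[C@]2(C)CC[C@H]1O4
F8 | step 17 | (E)-alkylidene lactone triol, the C12=C13 isomer of 27 | C[C@]1(CO)[C@H]2CC[C@H](CO)[C@@H](C/C=C3\CCOC3=O)[C@]2(C)CC[C@H]1O
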